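The numbers in the tables come from a simulation on assumed constants; scatter was added.

A plateau has no rate in it, and that was the first item at the meeting on blue, teal and red, where D at three different charges meets the same Z and E.

common to all: Z 0.011 M
- north: E 0.55 mM; D 46 µM; run made earlier
- west: E 0.55 mM; D 68 µM; run made earlier
- south: E 0.55 mM; D 89 µM; run made earlier
- blue: E 0.550 mM; D 54 µM; time 2.5 min
- teal: E 0.550 mM; D 78 µM; time 2.5 min
- red: E 0.550 mM; D 65 µM; time 2.5 min

| run | time / s | J / % | G / % | X / % | Z / % |
|---|---|---|---|---|---|
| north | 10.0 | 0 | 0.6 | 1.8 | 97.6 |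
| north | 25.0 | 0.4 | 0.5 | 2.9 | 96.8 |
| north | 50.0 | 0.4 | 0.7 | 4.8 | 94.7 |
| north | 80.0 | 0.8 | 0 | 4.3 | 94.2 |
| north | 120 | 0.7 | 0.5 | 3.6 | 95.2 |
| west | 10.0 | 0.8 | 0.8 | 2.2 | 96.6 |
| west | 25.0 | 0.3 | 0 | 5.6 | 95.0 |
| west | 50.0 | 0.3 | 0 | 6.3 | 92.9 |
| west | 80.0 | 0.9 | 0 | 5.4 | 92.6 |
| west | 120 | 0 | 0 | 6.7 | 93.1 |
| south | 10.0 | 0.7 | 0 | 3.0 | 96.3 |
| south | 25.0 | 0.7 | 0 | 5.8 | 92.1 |
| south | 50.0 | 0.6 | 0 | 7.6 | 92.1 |
| south | 80.0 | 0.6 | 0 | 8.5 | 91.5 |
| south | 120 | 0.6 | 0.2 | 8.7 | 90.5 |

(standard deviation of a reading: 0.5 percentage points)

- which of these there is most of at the end, counted by the Z in it, blue (Z / X / J / G)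
- which of these there is most of at the end, counted by the Z in it, teal (Z / X / J / G)
- which of these there is most of at the end, counted by the Z in it, red (Z / X / J / G)
- final amount of the leader among these, as a percentage of the Z charged, in blue
- final amount of the leader among these, as a percentage of the Z charged, in teal
- final amount of the leader among these, as a percentage of the Z charged, in red

- the earlier runs were read with a standard deviation of 0.5 percentage points

The kineticist reported that X climbs and then stays in the north, west and south runs, while Z at the last south reading still stands at 90.5%, far more than the X beside it, so she argued that the count to look for was how much X each D delivers and not how fast it does so.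

The chair proposed a zero for the scale: a D with even odds at each pass between delivering X and being lost delivers one X on average. The secretary then pooled the last readings of the north, west and south runs, each carrying the scatter, and got a reading of 10.3 for the number of X that one D delivers before it is lost at the 0.550 mM of E held in these runs, cX at the plateau over cD as charged, the turnover number N, which is about ten times the chair's zero.

He took it that each lost D holds one Z in J, J at the last south reading standing at 0.6%, with a scatter of 0.5 points, beside the 0.809% that one Z per D allows, so that the share of Z left at the plateau is one minus (N plus one) times cD/cZ. That reckoning gave him 94.5% in blue, 92.0% in teal and 93.3% in red.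

The forecast, reckoned apart and differing from these by little, named Z as leader in blue, Z in teal and Z in red, at 94.4%, 92% and 93.2%, taking the plateaus to suggest that “the catalyst dies rather than Z running out”.

The flasks gave Z, Z and Z as leaders, at 94.4% in blue, 91.7% in teal and 93.2% in red, each within the tolerance of the forecast.

Z + D → G (k = 1570 M⁻¹ s⁻¹); G ⇌ L (K = 2.21, k = 0.785 s⁻¹); L → D + X (k = 3.16 s⁻¹); G + E → J (k = 130 M⁻¹ s⁻¹) In red, the making of G from Z and D had 98% of its turnover behind it at 1.25 min, when J already held 97.9% of the catalyst charged, and D stood at 0% at 2.50 min, with X at 10.5 per D charged. For the neighbour flask, red with 0.0027 M of Z, N gives X at 24.8% and Z at 72.8%. That flask ended with X at 25.2% and Z at 72.3%.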